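**Retrosynthetic overview**
1. C8–CH3 (last bond): enantioselective phase-transfer methylation of the achiral, mirror-symmetric α-aryloxyacetophenone. It replaces one of the two enantiotopic α-hydrogens, sets (R) and finishes the molecule.
2. O–CH2: Williamson ether synthesis between 3,4,5-trimethoxyphenacyl bromide and 4-allyl-2,6-dimethoxyphenol. The phenol is used in the flask in which it forms.
3. Ring-B C4–allyl: para-Claisen cascade of allyl 2,6-dimethoxyphenyl ether. The ring loses its aromaticity twice (ortho-dienone, then para-dienone) before it re-aromatises.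
4. O–allyl: syringol plus allyl bromide.
5. Rings: none is built. Both benzene rings are bought, and ring B is dearomatised and restored in the cascade.

Assumption: CIP analysis of O[C@H](C)C(=O) gives (R). Bromoketone 4 and the known cinchonine-derived phase-transfer catalyst are taken as available.

**Step 1**
Reactants: 1 syringol (2,6-dimethoxyphenol); 2 allyl bromide
Product: 3 2-(allyloxy)-1,3-dimethoxybenzene
Conditions: K2CO3, acetone, reflux, 12 h
Reagents that add atoms: none
Why: Williamson ether synthesis (SN2), in which the potassium phenoxide of 1 attacks the unhindered allylic bromide at oxygen in a polar aprotic medium, and no stereocentre is formed.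

**Step 2**
Reactants: 3 2-(allyloxy)-1,3-dimethoxybenzene; 4 2-bromo-1-(3,4,5-trimethoxyphenyl)ethan-1-one
Product: 8 2-(4-allyl-2,6-dimethoxyphenoxy)-1-(3,4,5-trimethoxyphenyl)ethan-1-one, via ortho-dienone 5 (not isolated), via para-dienone 6 (not isolated), via methoxyeugenol 7 (not isolated)
Conditions: 3 neat, Ar, 205 °C, 2 h; cool to rt; then 4, K2CO3, acetone, reflux, 10 h (one pot)
Reagents that add atoms: none
Why: Because both ortho carbons carry OMe, the aromatic Claisen [3,3] shift gives the non-enolisable dienone 5, a Cope [3,3] shift carries the allyl group on to C4 (para-Claisen rearrangement), dienone 6 tautomerises to phenol 7, and its phenoxide displaces the primary α-keto bromide of 4 (Williamson, SN2), so that 8 has no stereocentre.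

**Step 3**
Reactants: 8 2-(4-allyl-2,6-dimethoxyphenoxy)-1-(3,4,5-trimethoxyphenyl)ethan-1-one
Product: 10 (R)-2-(4-allyl-2,6-dimethoxyphenoxy)-1-(3,4,5-trimethoxyphenyl)propan-1-one, via Z-enolate 9 (not isolated)
Conditions: MeI (5 equiv), CsOH·H2O (5 equiv), O(9)-allyl-N-(2,3,4-trifluorobenzyl)hydrocinchoninium bromide (10 mol %), CH2Cl2/n-hexane 1:1, −40 °C, 24 h; cold aq NH4Cl quench
Reagents that add atoms: iodomethane, CI
Why: Asymmetric phase-transfer alkylation, in which CsOH deprotonates the mirror-symmetric ketone 8 at the interface and the Z-enolate 9 enters the organic phase as a tight ion pair whose cinchonine-derived cation shields one face, so that MeI replaces only one of the two enantiotopic α-hydrogens and sets C8 as (R) (the pseudoenantiomeric cinchonidine series gives S with α-alkoxyacetophenones), while the more hindered product is not re-enolised at −40 °C.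

**Compound list**
1 | syringol (2,6-dimethoxyphenol) | COc1cccc(OC)c1O | starting material
2 | allyl bromide (3-bromoprop-1-ene) | C=CCBr | starting material
3 | 2-(allyloxy)-1,3-dimethoxybenzene | C=CCOc1c(OC)cccc1OC | intermediate
4 | 2-bromo-1-(3,4,5-trimethoxyphenyl)ethan-1-one | COc1cc(C(=O)CBr)cc(OC)c1OC | starting material
5 | 6-allyl-2,6-dimethoxycyclohexa-2,4-dien-1-one (racemic, not isolated) | C=CCC1(OC)C=CC=C(OC)C1=O | intermediate
6 | 4-allyl-2,6-dimethoxycyclohexa-2,5-dien-1-one (not isolated) | C=CCC1C=C(OC)C(=O)C(OC)=C1 | intermediate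
7 | 4-allyl-2,6-dimethoxyphenol (methoxyeugenol, not isolated) | C=CCc1cc(OC)c(O)c(OC)c1 | intermediate
8 | 2-(4-allyl-2,6-dimethoxyphenoxy)-1-(3,4,5-trimethoxyphenyl)ethan-1-one | C=CCc1cc(OC)c(OCC(=O)c2cc(OC)c(OC)c(OC)c2)c(OC)c1 | intermediate
9 | (Z)-enolate of 8, ion pair with the catalyst cation (anion drawn, not isolated) | C=CCc1cc(OC)c(O/C=C(\[O-])c2cc(OC)c(OC)c(OC)c2)c(OC)c1 | intermediate
10 | (R)-2-(4-allyl-2,6-dimethoxyphenoxy)-1-(3,4,5-trimethoxyphenyl)propan-1-one | C=CCc1cc(OC)c(O[C@H](C)C(=O)c2cc(OC)c(OC)c(OC)c2)c(OC)c1 | target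

**Total step count:** 3. **Longest linear sequence:** 3 (1 → 3 → 8 → 10).

**Steps most likely to fail**

Step 3 carries the highest risk. MeI is a small electrophile, so the ee may stay near 80–90 %. Some dimethylation or base-induced racemisation is also possible. The ee is read by chiral HPLC and, if needed, raised by recrystallisation or preparative chiral HPLC.

The fallback takes the stereocentre from the chiral pool and forms the C8–O bond with inversion. It sets out from 7, isolated after the thermal stage of step 2, and comes back at 10. Mitsunobu reaction of 7 with ethyl (S)-lactate (PPh3, DIAD, THF, 0 °C to rt) gives ethyl (R)-2-(4-allyl-2,6-dimethoxyphenoxy)propanoate F1. MeNH(OMe)·HCl with i-PrMgCl (THF, −20 °C) converts it into (R)-2-(4-allyl-2,6-dimethoxyphenoxy)-N-methoxy-N-methylpropanamide F2. Commercial 3,4,5-trimethoxyphenylmagnesium bromide (THF, −20 to 0 °C) then gives 10.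

Step 2 can fail in several ways at 205 °C: incomplete rearrangement, loss of the allyl group back to 1, or drift of allyl to propenyl. Any of these gives a dirty phenol for the etherification.

The fallback replaces the sigmatropic cascade by C–H borylation and cross-coupling. It sets out from 1 and comes back at 8. Alkylation of 1 with 4 (K2CO3, acetone, reflux) gives 2-(2,6-dimethoxyphenoxy)-1-(3,4,5-trimethoxyphenyl)ethan-1-one F3. Sterically controlled iridium-catalysed borylation ([Ir(OMe)(cod)]2, dtbpy, B2pin2, THF, 80 °C) attacks the only C–H without an ortho substituent, which is para to the ether oxygen. This gives 2-[2,6-dimethoxy-4-(4,4,5,5-tetramethyl-1,3,2-dioxaborolan-2-yl)phenoxy]-1-(3,4,5-trimethoxyphenyl)ethan-1-one F4. Suzuki–Miyaura allylation with 2 (Pd(PPh3)4, K2CO3, THF/H2O, 60 °C) gives 8.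

Step 1 carries the lowest risk, namely incomplete O-allylation or some C-allylation.

The fallback avoids the allyl ether and the rearrangement altogether. It sets out from 1 and comes back at 7. para-Bromination (NBS, CHCl3, −40 °C to rt) gives 4-bromo-2,6-dimethoxyphenol F5. Stille allylation with allyltributylstannane (Pd(PPh3)4, toluene, 100 °C) gives 7, which enters the second stage of step 2.

**Further compounds**
F1 | step 3 | ethyl (R)-2-(4-allyl-2,6-dimethoxyphenoxy)propanoate | C=CCc1cc(OC)c(O[C@H](C)C(=O)OCC)c(OC)c1
F2 | step 3 | (R)-2-(4-allyl-2,6-dimethoxyphenoxy)-N-methoxy-N-methylpropanamide | C=CCc1cc(OC)c(O[C@H](C)C(=O)N(C)OC)c(OC)c1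
F3 | step 2 | 2-(2,6-dimethoxyphenoxy)-1-(3,4,5-trimethoxyphenyl)ethan-1-one | COc1cccc(OC)c1OCC(=O)c1cc(OC)c(OC)c(OC)c1
F4 | step 2 | 2-[2,6-dimethoxy-4-(4,4,5,5-tetramethyl-1,3,2-dioxaborolan-2-yl)phenoxy]-1-(3,4,5-trimethoxyphenyl)ethan-1-one | COc1cc(B2OC(C)(C)C(C)(C)O2)cc(OC)c1OCC(=O)c1cc(OC)c(OC)c(OC)c1
F5 | step 1 | 4-bromo-2,6-dimethoxyphenol | COc1cc(Br)cc(OC)c1O
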